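**Plan**

1. Retrosynthesis: ring C is cut at O1–C2 (cyclodehydration) and C2–C3 (Baker–Venkataraman acyl shift), separating a ring A acetophenone from a ring B benzoic acid; the C8–prenyl bond leads back to phloracetophenone and the C1'–CO2H bond to a 4-(1,1-dimethylallyl)resorcinol.
2. Ring B is cut at C1'–C6', C1'–C2', C3'–C4' and C4'–C5' into a dienyl diazo ketone (C1', C4', C5', C6' plus the quaternary side chain) and a siloxyacetylene (C2', C3').
3. Enabling feature: ring B is a resorcinol with O2' and O4' meta to each other, the quaternary 1,1-dimethylallyl carbon on C5' ortho to O4' and para to O2', and C1', C3', C6' as CH. This phenol / meta-oxygen / ortho-alkyl pattern is what a vinylketene–siloxyalkyne benzannulation delivers, so the quaternary centre comes from an aliphatic acid and is never forced onto an arene.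
4. Forward: ring B is built first (steps 1–5) and carboxylated at C1' (steps 6–9); ring A is prepared separately (steps 10–11); the two are joined as an ester (step 12) and ring C closes last (steps 13–14).
5. Stereochemistry: the target has no stereocentre and no stereogenic double bond. The only stereochemical element on the way is the E-alkene of 4 and 6, set by the Horner–Wadsworth–Emmons reaction and consumed when ring B forms.

Key step: step 5

Remark on the chemistry: flavone numbering is used (ring A = C5–C8, ring C = the pyranone, ring B = C1'–C6'); 1,1-dimethylallyl = 2-methylbut-3-en-2-yl, prenyl = 3-methylbut-2-enyl, MOM = methoxymethyl.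

**Route**

Step 1
Reactants: 1 2,2-dimethylbut-3-enoic acid
Product: 2 2,2-dimethylbut-3-en-1-ol
Conditions: LiAlH4, Et2O, 0 °C to reflux; aq. NaOH work-up
Reagents that add atoms: none
Why: Hydride reduction of a carboxylic acid to the primary alcohol; the isolated vinyl group is inert to hydride and the quaternary carbon rules out any isomerisation.

Step 2
Reactants: 2 2,2-dimethylbut-3-en-1-ol
Product: 4 (E)-5,5-dimethylhepta-3,6-dien-2-one, via 2,2-dimethylbut-3-enal 3 (not isolated)
Conditions: Dess–Martin periodinane, CH2Cl2, 0 °C to rt; aq. NaHCO3/Na2S2O3 wash, dried solution used directly; (MeO)2P(O)CH2C(O)CH3, NaH, THF, 0 °C to rt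
Reagents that add atoms: dimethyl (2-oxopropyl)phosphonate, COP(=O)(CC(C)=O)OC
Why: Dess–Martin oxidation stops at aldehyde 3, which has no α-hydrogen (no enolisation, no drift into conjugation) but is volatile and is therefore carried on in solution, and the Horner–Wadsworth–Emmons reaction of the keto-phosphonate anion with this α-quaternary aldehyde should give the E-enone.

Step 3
Reactants: 4 (E)-5,5-dimethylhepta-3,6-dien-2-one
Product: 6 (E)-1-diazo-5,5-dimethylhepta-3,6-dien-2-one, via trifluoroacetyl diketone 5 (not isolated)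
Conditions: LiN(SiMe3)2, THF, −78 °C; CF3CO2CH2CF3, −78 °C; aq. HCl wash; then MeSO2N3, Et3N, H2O (1 equiv), MeCN, rt
Reagents that add atoms: methanesulfonyl azide, CS(=O)(=O)N=[N+]=[N-]
Why: Detrifluoroacetylative diazo transfer: the kinetic enolate can form only at the methyl group (the γ-carbon is quaternary), Claisen trifluoroacetylation activates that carbon toward the sulfonyl azide, and fragmentation expels the trifluoroacetyl group as its sulfonamide, which avoids the pyrazoline formation seen when diazomethane meets unsaturated acid chlorides.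

Step 4
Reactants: 7 acetylene
Product: 10 (triisopropylsilyloxy)acetylene, via lithium acetylide 8 (not isolated), via lithium ethynolate 9 (not isolated)
Conditions: C2H2 (excess), n-BuLi, THF, −78 °C; t-BuOOLi (from t-BuOOH and LiN(SiMe3)2, THF, −78 °C), −78 to −10 °C; i-Pr3SiOTf, −78 to 0 °C
Reagents that add atoms: tert-butyl hydroperoxide, CC(C)(C)OO; triisopropylsilyl trifluoromethanesulfonate, CC(C)[Si](OS(=O)(=O)C(F)(F)F)(C(C)C)C(C)C
Why: Oxidation of a lithium acetylide with lithium tert-butyl peroxide to the lithium ynolate followed by O-silylation with a bulky silyl triflate is the standard entry to triisopropylsilyl ynol ethers from terminal alkynes; excess dissolved acetylene should keep the acetylide monolithiated and the hard, hindered triflate should silylate on oxygen.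

Step 5
Reactants: 6 (E)-1-diazo-5,5-dimethylhepta-3,6-dien-2-one; 10 (triisopropylsilyloxy)acetylene
Product: 13 2-(2-methylbut-3-en-2-yl)-5-(triisopropylsilyloxy)phenol, via vinylketene 11 (not isolated), via siloxycyclobutenone 12 (not isolated)
Conditions: hν (medium-pressure Hg lamp, Pyrex filter, > 300 nm), 10 (1.5 equiv), degassed ClCH2CH2Cl, rt; then 80 °C
Reagents that add atoms: none
Why: Irradiation expels N2 from 6 and the Wolff 1,2-shift of the alkenyl group (forming C1'–C6') gives vinylketene 11, whose carbonyl carbon is attacked by the nucleophilic unsubstituted carbon of the oxygen-polarised alkyne 10 in a [2+2] cycloaddition (forming C3'–C4' and C1'–C2') to give 4-alkenyl-3-siloxycyclobutenone 12. On heating, 12 undergoes reversible conrotatory four-electron ring opening to a dienylketene, which closes ring B by a thermally allowed disrotatory six-electron electrocyclisation (C4'–C5') and tautomerises to the phenol; this is the photochemical Wolff variant of the Danheiser benzannulation, known for unsaturated α-diazo ketones with siloxyalkynes. No stereocentre survives: C4 of 12 forms as a racemate and is lost on ring opening, and C5' becomes aromatic. The step needs regiocontrol in the [2+2] event, which the alkyne polarisation supplies (the siloxy carbon bonds to the ketene α-carbon, so OSi ends meta to the new OH and para to C5'), and it needs the quaternary substituent on the outside of the dienylketene at the closing terminus, which the E-alkene of 6 secures. Chemoselectivity rests on exciting only the diazo ketone chromophore through Pyrex (the isolated vinyl group does not absorb there), on the bulky triisopropylsilyl group resisting the 1,3-shift to a silylketene at 80 °C, and on a modest excess of 10 to limit acylation of the product phenol by 11.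

Step 6
Reactants: 13 2-(2-methylbut-3-en-2-yl)-5-(triisopropylsilyloxy)phenol
Product: 14 4-(2-methylbut-3-en-2-yl)benzene-1,3-diol
Conditions: Bu4NF, THF, 0 °C; aq. NH4Cl
Reagents that add atoms: none
Why: Fluoride cleaves the aryl silyl ether at 0 °C without touching the alkene, and removing silicon now avoids a retro-Brook O-to-C silyl shift when C1' is lithiated in step 9.

Step 7
Reactants: 14 4-(2-methylbut-3-en-2-yl)benzene-1,3-diol
Product: 15 2,4-bis(methoxymethoxy)-1-(2-methylbut-3-en-2-yl)benzene
Conditions: NaH, MeOCH2Cl, DMF, 0 °C to rt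
Reagents that add atoms: chloromethyl methyl ether, COCCl
Why: Williamson-type alkylation of the bis-phenoxide with the small chloromethyl ether caps both oxygens, including the one beside the quaternary carbon, as acetals that tolerate organolithium and enolate chemistry.

Step 8
Reactants: 15 2,4-bis(methoxymethoxy)-1-(2-methylbut-3-en-2-yl)benzene
Product: 16 1-bromo-2,4-bis(methoxymethoxy)-5-(2-methylbut-3-en-2-yl)benzene
Conditions: NBS, MeCN, 0 °C, dark
Reagents that add atoms: N-bromosuccinimide, O=C1CCC(=O)N1Br
Why: Electrophilic aromatic bromination of a resorcinol diether goes to the position para to one oxygen and ortho to the other (C1'), since C3' is crowded between two alkoxy groups and C6' is meta to both, and under neutral conditions in the dark the electron-rich ring should react far faster than the monosubstituted alkene.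

Step 9
Reactants: 16 1-bromo-2,4-bis(methoxymethoxy)-5-(2-methylbut-3-en-2-yl)benzene
Product: 18 2,4-bis(methoxymethoxy)-5-(2-methylbut-3-en-2-yl)benzoic acid, via aryllithium 17 (not isolated)
Conditions: n-BuLi, THF, −78 °C; CO2 (g), −78 °C to rt; cold dilute HCl to pH 4
Reagents that add atoms: carbon dioxide, O=C=O
Why: Bromine–lithium exchange at −78 °C outruns ortho-deprotonation between the two acetal oxygens, the aryllithium is stabilised by the neighbouring methoxymethoxy group, and carboxylation with CO2 gives the benzoic acid, whose acetals should survive a brief, cold, mildly acidic work-up.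

Step 10
Reactants: 19 2,4,6-trihydroxyacetophenone
Product: 20 2,4,6-trihydroxy-3-(3-methylbut-2-enyl)acetophenone
Conditions: prenyl bromide (1 equiv), DBU, THF, 0 °C to rt
Reagents that add atoms: prenyl bromide, CC(C)=CCBr
Why: Phloroglucinol-type phenoxides are ambident and are alkylated on carbon by allylic bromides under amidine-base conditions; C3 and C5 of the symmetric acetophenone are equivalent, so mono-C-prenylation can give only one constitutional isomer, and limiting the bromide holds back bis-prenylation.

Step 11
Reactants: 20 2,4,6-trihydroxy-3-(3-methylbut-2-enyl)acetophenone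
Product: 21 2-hydroxy-4,6-bis(methoxymethoxy)-3-(3-methylbut-2-enyl)acetophenone
Conditions: MeOCH2Cl (2.2 equiv), i-Pr2NEt, CH2Cl2, 0 °C to rt
Reagents that add atoms: chloromethyl methyl ether, COCCl
Why: The non-chelated 4-hydroxyl is alkylated first and, of the two hydroxyls hydrogen-bonded to the ketone, the one flanked by H5 is far more accessible than the one between the acetyl and prenyl groups, so two equivalents should leave free the hydroxyl that must become O1 of an 8-prenylflavone (the position of the free hydroxyl is to be confirmed spectroscopically before use).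

Step 12
Reactants: 18 2,4-bis(methoxymethoxy)-5-(2-methylbut-3-en-2-yl)benzoic acid; 21 2-hydroxy-4,6-bis(methoxymethoxy)-3-(3-methylbut-2-enyl)acetophenone
Product: 22 2-acetyl-3,5-bis(methoxymethoxy)-6-(3-methylbut-2-enyl)phenyl 2,4-bis(methoxymethoxy)-5-(2-methylbut-3-en-2-yl)benzoate
Conditions: DCC, DMAP (cat.), CH2Cl2, 0 °C to rt
Reagents that add atoms: none
Why: Steglich esterification: the acylpyridinium formed from the O-acylisourea is reactive enough to acylate the hindered, chelated phenol, and neither partner carries another free nucleophile.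

Step 13
Reactants: 22 2-acetyl-3,5-bis(methoxymethoxy)-6-(3-methylbut-2-enyl)phenyl 2,4-bis(methoxymethoxy)-5-(2-methylbut-3-en-2-yl)benzoate
Product: 23 1-[2-hydroxy-4,6-bis(methoxymethoxy)-3-(3-methylbut-2-enyl)phenyl]-3-[2,4-bis(methoxymethoxy)-5-(2-methylbut-3-en-2-yl)phenyl]propane-1,3-dione
Conditions: LiN(SiMe3)2 (3 equiv), THF, −78 °C to rt; aq. NH4Cl
Reagents that add atoms: none
Why: Baker–Venkataraman rearrangement: the enolate of the aryl methyl ketone attacks the neighbouring aryl ester intramolecularly (a Claisen-type O-to-C acyl shift forming C2–C3), the diketone is held as its enolate/phenoxide until work-up, and the non-nucleophilic amide base spares the acetals and both unsaturated side chains.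

Step 14
Reactants: 23 1-[2-hydroxy-4,6-bis(methoxymethoxy)-3-(3-methylbut-2-enyl)phenyl]-3-[2,4-bis(methoxymethoxy)-5-(2-methylbut-3-en-2-yl)phenyl]propane-1,3-dione
Product: 25 2-[2,4-dihydroxy-5-(2-methylbut-3-en-2-yl)phenyl]-5,7-dihydroxy-8-(3-methylbut-2-enyl)chromen-4-one, via tetra-MOM flavone 24 (not isolated)
Conditions: HCl (3 M aq.)–MeOH–THF, rt (ring closure), then 45 °C (acetal cleavage)
Reagents that add atoms: none
Why: Acid-catalysed cyclodehydration: the only free hydroxyl (the one next to the prenyl group) adds to the ring B carbonyl and the hemiketal loses water to form O1–C2, which should fix the 8-prenyl regiochemistry before methanolysis of the four acetals; dilute HCl in methanol is the usual way to unmask methoxymethyl-protected prenylphenols, since an alkene ortho to a phenol is protonated only by much stronger acid.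

**Compound list**

1 | 2,2-dimethylbut-3-enoic acid | C=CC(C)(C)C(=O)O | starting material
2 | 2,2-dimethylbut-3-en-1-ol | C=CC(C)(C)CO | intermediate
3 | 2,2-dimethylbut-3-enal | C=CC(C)(C)C=O | intermediate
4 | (E)-5,5-dimethylhepta-3,6-dien-2-one | C=CC(C)(C)/C=C/C(C)=O | intermediate
5 | (E)-1,1,1-trifluoro-7,7-dimethylnona-5,8-diene-2,4-dione | C=CC(C)(C)/C=C/C(=O)CC(=O)C(F)(F)F | intermediate
6 | (E)-1-diazo-5,5-dimethylhepta-3,6-dien-2-one | C=CC(C)(C)/C=C/C(=O)C=[N+]=[N-] | intermediate
7 | acetylene | C#C | starting material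
8 | lithium acetylide | [Li]C#C | intermediate
9 | lithium ethynolate | [Li+].[O-]C#C | intermediate
10 | (triisopropylsilyloxy)acetylene | C#CO[Si](C(C)C)(C(C)C)C(C)C | intermediate
11 | (E)-5,5-dimethylhepta-1,3,6-trien-1-one (vinylketene) | C=CC(C)(C)/C=C/C=C=O | intermediate
12 | 4-[(E)-3,3-dimethylpenta-1,4-dienyl]-3-(triisopropylsilyloxy)cyclobut-2-en-1-one (racemic) | O=C1C=C(O[Si](C(C)C)(C(C)C)C(C)C)C1/C=C/C(C)(C)C=C | intermediate
13 | 2-(2-methylbut-3-en-2-yl)-5-(triisopropylsilyloxy)phenol | C=CC(C)(C)c1ccc(O[Si](C(C)C)(C(C)C)C(C)C)cc1O | intermediate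
14 | 4-(2-methylbut-3-en-2-yl)benzene-1,3-diol | C=CC(C)(C)c1ccc(O)cc1O | intermediate
15 | 2,4-bis(methoxymethoxy)-1-(2-methylbut-3-en-2-yl)benzene | C=CC(C)(C)c1ccc(OCOC)cc1OCOC | intermediate
16 | 1-bromo-2,4-bis(methoxymethoxy)-5-(2-methylbut-3-en-2-yl)benzene | C=CC(C)(C)c1cc(Br)c(OCOC)cc1OCOC | intermediate
17 | [2,4-bis(methoxymethoxy)-5-(2-methylbut-3-en-2-yl)phenyl]lithium | [Li]c1cc(C(C)(C)C=C)c(OCOC)cc1OCOC | intermediate
18 | 2,4-bis(methoxymethoxy)-5-(2-methylbut-3-en-2-yl)benzoic acid | C=CC(C)(C)c1cc(C(=O)O)c(OCOC)cc1OCOC | intermediate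
19 | 2,4,6-trihydroxyacetophenone | CC(=O)c1c(O)cc(O)cc1O | starting material
20 | 2,4,6-trihydroxy-3-(3-methylbut-2-enyl)acetophenone | CC(=O)c1c(O)cc(O)c(CC=C(C)C)c1O | intermediate
21 | 2-hydroxy-4,6-bis(methoxymethoxy)-3-(3-methylbut-2-enyl)acetophenone | CC(=O)c1c(O)c(CC=C(C)C)c(OCOC)cc1OCOC | intermediate
22 | 2-acetyl-3,5-bis(methoxymethoxy)-6-(3-methylbut-2-enyl)phenyl 2,4-bis(methoxymethoxy)-5-(2-methylbut-3-en-2-yl)benzoate | CC(=O)c1c(OC(=O)c2cc(C(C)(C)C=C)c(OCOC)cc2OCOC)c(CC=C(C)C)c(OCOC)cc1OCOC | intermediate
23 | 1-[2-hydroxy-4,6-bis(methoxymethoxy)-3-(3-methylbut-2-enyl)phenyl]-3-[2,4-bis(methoxymethoxy)-5-(2-methylbut-3-en-2-yl)phenyl]propane-1,3-dione | O=C(CC(=O)c1cc(C(C)(C)C=C)c(OCOC)cc1OCOC)c1c(O)c(CC=C(C)C)c(OCOC)cc1OCOC | intermediate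
24 | 5,7-bis(methoxymethoxy)-2-[2,4-bis(methoxymethoxy)-5-(2-methylbut-3-en-2-yl)phenyl]-8-(3-methylbut-2-enyl)chromen-4-one | C=CC(C)(C)c1cc(-c2cc(=O)c3c(OCOC)cc(OCOC)c(CC=C(C)C)c3o2)c(OCOC)cc1OCOC | intermediate
25 | 2-[2,4-dihydroxy-5-(2-methylbut-3-en-2-yl)phenyl]-5,7-dihydroxy-8-(3-methylbut-2-enyl)chromen-4-one (CNP0315714.0) | C=CC(C)(C)c1cc(-c2cc(=O)c3c(O)cc(O)c(CC=C(C)C)c3o2)c(O)cc1O | target

**Count and risks**

Total steps: 14. Longest linear sequence: 11 steps (1, 2, 3, 5, 6, 7, 8, 9, 12, 13, 14).

Step 4 (siloxyacetylene). What may go wrong: disproportionation of monolithium acetylide to insoluble dilithium acetylide while the oxidation warms, silylation of tert-butoxide in competition with the ynolate, or loss of the volatile, hydrolytically sensitive product on isolation. Fallback: give up the silyl ynol ether and use commercial ethoxyacetylene (C#COCC), the classical alkynyl ether partner of the same benzannulation. This sets out from 6 and comes back to the route at 15. Photolysis of 6 with ethoxyacetylene should pass through 3-ethoxy-4-[(E)-3,3-dimethylpenta-1,4-dienyl]cyclobut-2-en-1-one F1 (not isolated) and, after heating, give 5-ethoxy-2-(2-methylbut-3-en-2-yl)phenol F2. Because a thiolate dealkylates the ether of a phenoxide only sluggishly, the free hydroxyl is capped first (NaH, MeOCH2Cl) to give 4-ethoxy-2-(methoxymethoxy)-1-(2-methylbut-3-en-2-yl)benzene F3. NaSEt in DMF at 140 °C then removes the ethyl group to give 3-(methoxymethoxy)-4-(2-methylbut-3-en-2-yl)phenol F4, and a second methoxymethylation gives 15.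

Step 5 (benzannulation). What may go wrong: photochemical E-to-Z isomerisation or carbene side reactions in place of the Wolff shift, dimerisation of the vinylketene, slow six-electron closure onto a terminus carrying a quaternary carbon, or acylation of the product phenol by the ketene. Fallback: an aromatic Claisen rearrangement on a preformed resorcinol ring, all known chemistry. It sets out from no numbered compound but from commercial 2,4-dihydroxybenzaldehyde (O=Cc1ccc(O)cc1O), and comes back to the route at 18. Alkylation of the non-chelated 4-hydroxyl (prenyl bromide, K2CO3, acetone) gives 2-hydroxy-4-(3-methylbut-2-enyloxy)benzaldehyde F5, and methoxymethylation (MeOCH2Cl, i-Pr2NEt) gives 2-(methoxymethoxy)-4-(3-methylbut-2-enyloxy)benzaldehyde F6. [3,3]-Rearrangement in N,N-diethylaniline at about 190 °C should deliver the reverse-prenyl group to the less hindered ortho position C5 and give 4-hydroxy-2-(methoxymethoxy)-5-(2-methylbut-3-en-2-yl)benzaldehyde F7. A second methoxymethylation gives 2,4-bis(methoxymethoxy)-5-(2-methylbut-3-en-2-yl)benzaldehyde F8, and Pinnick oxidation (NaClO2, NaH2PO4, 2-methylbut-2-ene, t-BuOH–H2O) gives 18.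

Step 14 (ring C closure and deprotection). What may go wrong: acid-promoted addition of the liberated 7-hydroxyl to the 8-prenyl double bond, or loss of the acetal on the second ortho oxygen of 23 before ring closure, so that either oxygen closes ring C and the 6- and 8-prenyl series mix. Fallback: keep ring A capped with acid-stable allyl ethers through the acid step and unmask it under neutral conditions. This sets out from 20 and 18 and comes back to the route at 25. Allylation of 20 (allyl bromide, K2CO3, acetone, reflux; the hindered chelated hydroxyl next to the prenyl group should stay free) gives 4,6-bis(allyloxy)-2-hydroxy-3-(3-methylbut-2-enyl)acetophenone F9. Esterification with 18 as in step 12 gives 2-acetyl-3,5-bis(allyloxy)-6-(3-methylbut-2-enyl)phenyl 2,4-bis(methoxymethoxy)-5-(2-methylbut-3-en-2-yl)benzoate F10, and the acyl shift of step 13 gives 1-[4,6-bis(allyloxy)-2-hydroxy-3-(3-methylbut-2-enyl)phenyl]-3-[2,4-bis(methoxymethoxy)-5-(2-methylbut-3-en-2-yl)phenyl]propane-1,3-dione F11. HCl–MeOH closes ring C to 5,7-bis(allyloxy)-2-[2,4-bis(methoxymethoxy)-5-(2-methylbut-3-en-2-yl)phenyl]-8-(3-methylbut-2-enyl)chromen-4-one F12 (not isolated) and then removes only the two ring B acetals to give 5,7-bis(allyloxy)-2-[2,4-dihydroxy-5-(2-methylbut-3-en-2-yl)phenyl]-8-(3-methylbut-2-enyl)chromen-4-one F13. Pd(PPh3)4 with morpholine in THF at rt (zerovalent palladium, allyl transfer to the amine) cleaves both allyl ethers and gives 25.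

Further compounds

F1 | step 4 | 3-ethoxy-4-[(E)-3,3-dimethylpenta-1,4-dienyl]cyclobut-2-en-1-one (racemic) | CCOC1=CC(=O)C1/C=C/C(C)(C)C=C
F2 | step 4 | 5-ethoxy-2-(2-methylbut-3-en-2-yl)phenol | C=CC(C)(C)c1ccc(OCC)cc1O
F3 | step 4 | 4-ethoxy-2-(methoxymethoxy)-1-(2-methylbut-3-en-2-yl)benzene | C=CC(C)(C)c1ccc(OCC)cc1OCOC
F4 | step 4 | 3-(methoxymethoxy)-4-(2-methylbut-3-en-2-yl)phenol | C=CC(C)(C)c1ccc(O)cc1OCOC
F5 | step 5 | 2-hydroxy-4-(3-methylbut-2-enyloxy)benzaldehyde | CC(C)=CCOc1ccc(C=O)c(O)c1
F6 | step 5 | 2-(methoxymethoxy)-4-(3-methylbut-2-enyloxy)benzaldehyde | CC(C)=CCOc1ccc(C=O)c(OCOC)c1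
F7 | step 5 | 4-hydroxy-2-(methoxymethoxy)-5-(2-methylbut-3-en-2-yl)benzaldehyde | C=CC(C)(C)c1cc(C=O)c(OCOC)cc1O
F8 | step 5 | 2,4-bis(methoxymethoxy)-5-(2-methylbut-3-en-2-yl)benzaldehyde | C=CC(C)(C)c1cc(C=O)c(OCOC)cc1OCOC
F9 | step 14 | 4,6-bis(allyloxy)-2-hydroxy-3-(3-methylbut-2-enyl)acetophenone | CC(=O)c1c(O)c(CC=C(C)C)c(OCC=C)cc1OCC=C
F10 | step 14 | 2-acetyl-3,5-bis(allyloxy)-6-(3-methylbut-2-enyl)phenyl 2,4-bis(methoxymethoxy)-5-(2-methylbut-3-en-2-yl)benzoate | CC(=O)c1c(OC(=O)c2cc(C(C)(C)C=C)c(OCOC)cc2OCOC)c(CC=C(C)C)c(OCC=C)cc1OCC=C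
F11 | step 14 | 1-[4,6-bis(allyloxy)-2-hydroxy-3-(3-methylbut-2-enyl)phenyl]-3-[2,4-bis(methoxymethoxy)-5-(2-methylbut-3-en-2-yl)phenyl]propane-1,3-dione | O=C(CC(=O)c1cc(C(C)(C)C=C)c(OCOC)cc1OCOC)c1c(O)c(CC=C(C)C)c(OCC=C)cc1OCC=C
F12 | step 14 | 5,7-bis(allyloxy)-2-[2,4-bis(methoxymethoxy)-5-(2-methylbut-3-en-2-yl)phenyl]-8-(3-methylbut-2-enyl)chromen-4-one | C=CCOc1cc(OCC=C)c2c(=O)cc(-c3cc(C(C)(C)C=C)c(OCOC)cc3OCOC)oc2c1CC=C(C)C
F13 | step 14 | 5,7-bis(allyloxy)-2-[2,4-dihydroxy-5-(2-methylbut-3-en-2-yl)phenyl]-8-(3-methylbut-2-enyl)chromen-4-one | C=CCOc1cc(OCC=C)c2c(=O)cc(-c3cc(C(C)(C)C=C)c(O)cc3O)oc2c1CC=C(C)C
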